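To whoever takes the bench: the teal flask is running closed and stirred, and this note says what you will find in it.

| flask | left-handed substrate | right-handed substrate | coupling partner | remark | time |
|---|---|---|---|---|---|
| teal | 0.10 M | 0.10 M | 0.25 M | the very flask that is asked about, followed so far |  |
| green | 0.050 M | 0.050 M | 0.25 M | run made earlier |  |
| flask | 0.10 M | 0.10 M | 0.250 M |  | 5.0 min |

- teal (time / s: left-handed product / %, right-handed product / %, left-handed substrate / %): 10.0: 2.4, 1.0, 36.5; 20.0: 3.1, 1.6, 32.5; 30.0: 4.9, 2.8, 30.2; 50.0: 4.9, 2.7, 31.4; 60.0: 5.6, 3.8, 29.2; 90.0: 6.3, 2.9, 29.9
- green (time / min: left-handed product / %, right-handed product / %, left-handed substrate / %): 0.250: 2.2, 1.4, 33.9; 0.667: 4.6, 2.7, 30.9; 1.33: 6.8, 3.1, 30.0; 2.00: 7.8, 3.4, 29.1; 2.50: 7.6, 4.3, 29.3; 4.00: 9.2, 5.6, 29.0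

(scatter of a reading: 0.5 percentage points)

- coupling partner is single-handed; left-handed substrate and right-handed substrate are mirror images of each other, charged as a racemate, each of them at the stated concentration
- what has gone into achiral form counts as reacted
- an excess is the difference of the two amounts in percent of their sum
- an excess is below zero if the other one leads
- the handed part of coupling partner does not stay in what it makes, so the products of the two hands are mirror images too

Follow one coupling partner molecule that ends in product: at the fork it takes one hand or the other. Pool the product readings of both runs, and the difference over the sum comes to 29.9%. Call this E, the fork excess. It means a selectivity factor of 1.85, left over right.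

E holds while the two substrates stand level. In the teal flask, left-handed substrate has lost 20 percentage points by 30.0 s, while left-handed product holds 4.9%, so by these readings more went to the achiral form than to product. I take that exchange to keep the hands level, so I expect E at both times.

The left-handed substrate reading lies flat at nearly one level in both runs: 29.9% at 90.0 s in the teal flask, 29.0% at 4.00 min in the green run. The green run was followed longer, so I borrow its last reading for the teal flask at 5.0 min. With the other hand equal, I commit to 42.0% reacted.

So don't hurry the sample for a better excess: the first three readings of both runs give 31.1%, the last three 29.2%, and with a scatter of 0.5 points on readings this small I read no trend in that gap.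

- excess of left-handed product over right-handed product in the product at 30 s
- excess of left-handed product over right-handed product in the product at 5.0 min
- part of the left-handed substrate and right-handed substrate charged together that has reacted at 5.0 min

The forecast gives 30%, 30% and 42.5%, with the excess “with no trend in time, as expected when the pools stay nearly equal”.

The flask gives 30.7%, 30.8% and 42.3%.

    coupling partner + left-handed substrate → left-handed product (k = 0.0250 M⁻¹ s⁻¹)
    coupling partner + right-handed substrate → right-handed product (k = 0.0130 M⁻¹ s⁻¹)
    left-handed substrate ⇌ achiral form (K = 0.970, k = 0.0410 s⁻¹)
    right-handed substrate ⇌ achiral form (K = 0.970, k = 0.0410 s⁻¹)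
    coupling partner ⇌ dormant form (K = 0.0860, k = 0.00430 s⁻¹)
    2 coupling partner → self-condensation product (k = 0.100 M⁻¹ s⁻¹)
    coupling partner → decomposed reagent (k = 0.00200 s⁻¹)

In the teal flask at 5.0 min, E splits the 14.3% of product so that 9.29% is left-handed, and the flask holds 9.36%. A neighbouring flask starts with 1.0 M of coupling partner, which is 10.0 equiv to left-handed substrate, all else unchanged. Its product at 5.0 min is 22.7%, of which E puts 14.8% on the left, and that flask holds 14.8%. Its excess is 30.0%. The neighbouring flask has 48.0% reacted, with 0.99% of its coupling partner left.

All runs are simulated from invented constants.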